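Start from the leftover in amber: after 4.00 h, 83.0% of the G charged is not L, and the readings don't say how much of that still stands as solid.

| setting | amber | ochre | green | maple | birch | cedar | larch |
|---|---|---|---|---|---|---|---|
| G | 0.050 M | 0.050 M | 0.075 M | 0.050 M | 0.050 M | 0.050 M | 0.050 M |
| Z | 0.067 M | 0.15 M | 0.10 M | 0.100 M | 0.100 M | 0.100 M | 0.100 M |
| D | 0.065 M | 0.065 M | 0.065 M | 0.0650 M | 0.0650 M | 0.0650 M | 0.0650 M |
| temperature | 65 °C | 98 °C | 65 °C | 50 °C | 110 °C | 90 °C | 70 °C |
| remark | run made earlier | run made earlier | run made earlier |  |  |  |  |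
| time |  |  |  | 6.0 h | 6.0 h | 6.0 h | 6.0 h |

amber run (percent of the G charged): time / h: L / % = 0.250: 2; 0.667: 2; 1.33: 5; 4.00: 17

ochre run (percent of the G charged): time / min: L / % = 12.0: 2; 20.0: 5; 30.0: 4; 40.0: 7

green run (percent of the G charged): time / h: L / % = 0.417: 1; 1.33: 3; 2.50: 6; 4.00: 14

(standard deviation of a reading: 1.5 percentage points)

- given per volume of solution although it is solid: G
- the earlier runs were read with a standard deviation of 1.5 percentage points
- at the start none of G is in solution
- what has only dissolved of G counts as not reacted

- the best flask by amount of L, in percent of the G charged; "all alike" if 1.5 percentage points covers them all (maple / birch / cedar / larch / all alike)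
- amount of L at the end, in percent of the G charged, maple
- amount of L at the end, in percent of the G charged, birch
- amount of L at the end, in percent of the G charged, cedar
- amount of L at the end, in percent of the G charged, larch

Set green beside amber, both at 65 °C and both read at 4.00 h. Green holds 1.50 times the G and 1.49 times the Z, yet it reads less in percent, 14% against 17%. Turn each percentage into a molarity of L, then divide by the Z charged and by the time: amber gives 0.0317 h⁻¹ and green 0.0263 h⁻¹.

Take as the zero of the scale a flask of zero order in the G charged, where this ratio of green to amber is one. If L followed the charge, the ratio would be 1.50. The reading is 0.830, with a scatter of 1.5 percentage points on each percentage. G per Z is alike in the two flasks, 0.746 in amber and 0.750 in green, so equal L per Z would give equal percentages, and the gap of 3 points between amber and green is this same ratio seen in percent. Against that scatter, take the two values as one.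

Call the mean, 0.0290 h⁻¹, the Z yield w: moles of L formed per mole of Z charged per hour. Ochre gives 0.0350 h⁻¹ at 98 °C, but its readings stop at 40.0 min, so they show nothing of L over a long hot run. Reckon larch from w, about 34.8%, and leave the hotter flasks open.

The forecast gives maple 21%, birch 38%, cedar 35% and larch 29%, with birch best: “Birch is only tentatively best”.

The flasks give maple 12.3%, birch 22.5%, cedar 17.5% and larch 27.9%, so larch is best.

    X + D → J (k = 3.80 M⁻¹ min⁻¹, Ea = 76.0 kJ mol⁻¹)
    L ⇌ Q (K = 1.60, k = 0.170 min⁻¹, Ea = 108 kJ mol⁻¹, ΔH = −22.0 kJ mol⁻¹)
    X + Z → L (k = 3.40 M⁻¹ min⁻¹, Ea = 76.0 kJ mol⁻¹)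
    G ⇌ X, rate k4*(cs4 - [X]) while solid is left; crystals form when [X] > cs4 (solubility = 5.40 mM, k = 0.0570 min⁻¹)
    (constants at 110 °C)

In birch, Q stands at 35.9% beside L at 22.5%, with G at 0%. Larch has a Z yield of 0.0232 h⁻¹, below w. Maple has 0.0103 h⁻¹. A neighbour of maple charged with 0.020 M of G reaches 30.9%, and its Z yield is 0.0103 h⁻¹.

All runs are simulated with made-up constants.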